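All runs are simulated for substances that don't exist, noise included.

What share of Thursday's substrate is still target at 20 min? That hangs on what becomes of target once it is made, so I start from the end state.

| flask | substrate | coupling partner | catalyst | target | time |
|---|---|---|---|---|---|
| Tuesday's | 250 mM | 300 mM | 0.500 mM |  |  |
| Friday's | 250 mM | 300 mM | 0.500 mM | 120 mM |  |
| Monday's | 250 mM | 300 mM | 1.50 mM |  |  |
| Thursday's | 83.0 mM | 900 mM | 0.500 mM |  | 20 min |

| run | time / min | [target] / mM |
|---|---|---|
| Tuesday's run | 0.72 | 5.5 |
| Tuesday's run | 2.2 | 17.7 |
| Tuesday's run | 4.2 | 41.3 |
| Tuesday's run | 6.6 | 75.5 |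
| Tuesday's run | 9.4 | 111.4 |
| Tuesday's run | 13 | 134.8 |
| Tuesday's run | 16 | 145.8 |
| Tuesday's run | 20 | 152.5 |
| Friday's run | 0.72 | 152.4 |
| Friday's run | 2.2 | 203.2 |
| Friday's run | 4.2 | 239.9 |
| Friday's run | 6.6 | 257.9 |
| Friday's run | 9.4 | 265.1 |
| Friday's run | 13 | 269.4 |
| Friday's run | 16 | 270.0 |
| Friday's run | 20 | 272.2 |
| Monday's run | 0.72 | 12.5 |
| Monday's run | 2.2 | 44.7 |
| Monday's run | 4.2 | 88.5 |
| Monday's run | 6.6 | 126.9 |
| Monday's run | 9.4 | 150.9 |
| Monday's run | 13 | 163.3 |
| Monday's run | 16 | 168.0 |
| Monday's run | 20 | 171.2 |

(readings scatter by 0.8 mM)

* the power of [catalyst] that the first rate follows, about the charge of the Tuesday's run; measure it at two percent of substrate made into target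
* target in the Thursday's run at 20 min, as a share of the substrate charged

- Overall: substrate + coupling partner -> target, with catalyst as catalyst.
- Constant volume, constant temperature.
- A reading of a species includes what of it is bound.
- "The second partner" is coupling partner.
- An order is taken over about fifteen percent of the charge, up and down.

I read the top and bottom rows of the tables. Tuesday's flask starts at 7.64 mM min⁻¹ and Friday's flask at 45.0 mM min⁻¹, faster than Tuesday's, so target speeds its own making. Yet Friday's last two rows give 0.550 mM min⁻¹ with twice the target of the first interval, so I take the flat end as a reactant ending, not as a tired catalyst.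

Friday gains 152 mM, although its 300 mM of coupling partner exceeds its 250 mM of substrate. I suppose that target is lost to a side product by taking a further partner, and that Friday's partner is used up at 20 min. Made plus lost is then 300 mM and made minus lost is 152 mM, so 226 mM was made, 73.9 mM lost and 23.9 mM of substrate left.

If target-aided making and loss both scale with target and partner, their ratio follows substrate, and they balance at 31.5 mM of substrate (the inverse of a selectivity factor). Friday's extra first rate, with 136 mM of target present, then gives a life of 25.3 min at Friday's partner charge. Since life goes inversely with partner, Thursday's charge gives 8.44 min, the life of target in partner.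

Thursday's partner exceeds twice its substrate by 734 mM, so my end state holds no target. Substrate times partner matches Tuesday's, so I take a steady 7.64 mM min⁻¹, which uses the substrate in 10.9 min. Building and decaying with that life leaves 19.0%. The first readings of Monday and Tuesday give a catalyst power of 0.747.

The forecast gives 90% (72% to 99%) and a power of 0.74 (0.58 to 0.92), holding that “that exposure would nearly consume substrate”, and on the share my 19.0% differs from it.

    catalyst + substrate ⇌ catalyst-substrate complex, settled at all times (3.090 M⁻¹)
    catalyst-substrate complex + coupling partner ⇌ ternary complex, settled at all times (0.8200 M⁻¹)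
    ternary complex → target + catalyst (115.2 min⁻¹)
    substrate + coupling partner + target → 2 target (5.496 M⁻² min⁻¹)
    target + coupling partner → side product (0.1938 M⁻¹ min⁻¹)

Thursday's flask gives 12.1%, which is 10.0 mM of target at 20 min, and the power is 0.76. The last step above has target taking partner to side product, and its constant gives a life of 5.73 min at Thursday's partner charge, shorter than my 8.44 min. The life serves on Monday's flask too. At 6.49 min its target made stands at 125 mM, so its partner is at most 175 mM, and that constant gives target there a life of at least 29.5 min.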